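## Analysis of the target

Sideroxylonal A (22) is a chroman whose pyran ring (O1, C2, C3, C4) is fused along C4a–C8a to ring A (C4a, C5, C6, C7, C8, C8a), a fully substituted phloroglucinol with oxygen at C5, C7 and C8a (the last as O1) and formyl groups at C6 and C8. C2 carries ring B (3,5-diformyl-2,4,6-trihydroxyphenyl), C3 an isopropyl group and C4 an isobutyl group. The three contiguous stereocentres are (2R,3R,4S): the aryl group is trans to the isopropyl group and the isopropyl group is cis to the isobutyl group, so both alkyl groups lie on one face and ring B on the other. The sensitive points are the four aldehydes, the six phenols and above all the C2–O1 bond, a benzylic aryl ether next to a 2,4,6-trioxygenated ring that ionises under acid for as long as ring B is electron-rich. The difficulties are the 3,4-cis arrangement of two branched alkyl groups beside a 2,3-trans aryl group, two hexasubstituted arenes, and the timing of four formylations against an acid-labile centre. The strategy rests on one feature of ring A: its C4a=C8a edge, with O1 on C8a, is formally the enol ether double bond of a 3,4-dihydro-2H-pyran. A dihydropyran that already holds C2, C3 and C4 can therefore become the chroman by growing C5, C6, C7 and C8 onto that double bond.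

## Retrosynthetic reasoning

**22 from 21.** The last cut removes four O-alkyl groups: three methyl ethers on ring B and one ethyl ether at C7. It is placed last because free polyphenols would interfere with every earlier step. Each alkoxy group in 21 is ortho to a formyl group, so a chelating boron halide can cleave them all in one operation.

**21 from 20.** The four C–CHO bonds at C6, C8, C3′ and C5′ are cut together. All four positions lie between two oxygen substituents, and late formylation keeps the aldehydes out of the organometallic and photochemical steps. The forward reaction is an exhaustive Rieche formylation.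

**20 from 14 and 15.** This is the strategic cut. C8–C8a, C7–C8, C5–C6 and C4a–C5 are broken, which removes C5 to C8 of ring A and leaves a dihydropyran with all three stereocentres. The oxygen pattern follows from the fragments: O1 comes from the pyran, the free C5 hydroxyl from the ketone oxygen of 14, and the C7 ether from the ynol ether 15. The forward step must convert the diazo ketone into a vinylketene, join it to 15 with the oxygen-bearing alkyne carbon at C8, and close ring A onto C4a. It runs under neutral, light-driven conditions that do not touch C2–O1. A silyl ynol ether is the more usual partner, but the ethyl ynol ether 15 is a stock reagent. Its ethyl group leaves with the methyl groups in the last step and is small enough not to shield C6 and C8 during formylation.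

**14 from 12, and 12 from 10 through 11.** The C–N2 bond is cut back to a methyl ketone (diazo transfer), and the acetyl C–CH3 bond back to the ester by way of the Weinreb amide 11. This path is chosen over an acid chloride route because it stays basic throughout and is the established access to α,β-unsaturated α′-diazo ketones.

**10 from 7 and 8.** The C2–aryl bond is cut so that ring B enters as the nucleophile 8 on the oxocarbenium ion 9, which is formed from the acetal 7. In 9 the isopropyl and isobutyl groups sit on the same face, so the arene should enter from the other face and give the 2,3-trans relationship directly. Carrying the aryl group on the alkene partner of the cycloaddition, as a (Z)-styrene, was not adopted. Such a di-ortho-substituted (Z)-styrene is twisted out of conjugation, its ring CH positions would compete as nucleophiles for the activated keto ester, and the all-cis adduct would need a C2 inversion with no clear driving force in the dihydropyran. In the chroman that driving force exists: the C5 oxygen forces the C4 isobutyl group pseudoaxial, and only the 2,3-trans isomer can then hold both isopropyl and aryl equatorial. A C2 error would therefore still be correctable after the key step.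

**7 from 3 and 6.** O1–C2 and C3–C4 are cut in an inverse-electron-demand hetero-Diels–Alder reaction between the keto ester 3 and the (Z)-enol ether 6. One step builds the ring with the enol ether double bond and the C8a carboxyl already in place. The (Z)-geometry and the endo mode fix 3,4-cis, and a chiral Lewis acid catalyst fixes the absolute configuration.

**3 from 1 and 2; 6 from 4 and 5.** The enone C=C of 3 is cut to aldehyde 1 and the keto-stabilised ylide 2 (Wittig), which avoids a crossed aldol between two enolisable carbonyl compounds. The isopropyl–vinyl bond of 6 is cut to the (Z)-bromide 4 and Grignard reagent 5, a stereoretentive cross-coupling that should deliver the (Z)-geometry pure.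

## Alternatives that were turned down

**Alternative 1:** conjunctive cross-coupling across an alkenylboronate.
- Disconnection: the C3–isopropyl bond and the C4–C4a bond, made together across the double bond of a (Z)-alkenylboronate.
- Forward key step: isopropyllithium A3 adds to boron in 4,4,5,5-tetramethyl-2-[(Z)-4-methylpent-1-enyl]-1,3,2-dioxaborolane A2. The ate complex then reacts with 2,4,6-trimethoxyphenyl trifluoromethanesulfonate A4 under palladium catalysis with a chiral ferrocenyl bisphosphine. The isopropyl group shifts from boron to C3 while the aryl group is delivered to C4 on the opposite face, which should give 2-[(3R,4S)-2,6-dimethyl-4-(2,4,6-trimethoxyphenyl)heptan-3-yl]-4,4,5,5-tetramethyl-1,3,2-dioxaborolane A1.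
- For: one catalytic three-component step sets C3 and C4 by catalyst control, ring A arrives intact, and no photochemistry is needed. On the security of ring A and on catalyst control of C3 and C4 it is at least as strong as the chosen route.
- Against: the migrating group is secondary and the alkene of A2 is β-substituted. Both slow the metallate shift and favour direct transfer of isopropyl to palladium. The aryl–palladium species from A4 is hindered by two ortho methoxy groups.
- Against, after A1: the C3–B bond must still become the C3–C2 bond with a third stereocentre, one of two equivalent ortho methoxy groups must be freed to become O1, and the ring must be closed at an ionisable benzylic carbon.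
- Comparison: the chosen route obtains O1, the pyran ring and C2 within two steps of its stereodefining step and differentiates the ring A oxygens without any selective demethylation.

**Alternative 2:** desymmetrising Prins cyclisation.
- Disconnection: O1–C2 and C2–C3.
- Forward key step: 2-(2,6-dimethylhepta-2,5-dien-4-yl)-3,5-dimethoxyphenol A6 condenses with 2,4,6-trimethoxybenzaldehyde A7 under a confined chiral Brønsted acid. One enantiotopic alkene attacks the O-aryl oxocarbenium ion and should give (2R,3S,4S)-5,7-dimethoxy-4-(2-methylprop-1-enyl)-3-(prop-1-en-2-yl)-2-(2,4,6-trimethoxyphenyl)chroman A5.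
- For: all three stereocentres and the pyran ring form in one catalytic step with both arenes in place. In convergence up to the chroman it is stronger than the chosen route.
- Against: the same cation is the intermediate of Friedel–Crafts hydroxyalkylation at the free positions of the electron-rich ring of A6. A confined acid has little room for a di-ortho-substituted aryl group and two branched arms. The 3,4-cis relationship requires the non-reacting arm to sit axial in the chair-like transition state. The two alkenes of A5 must afterwards be saturated without hydrogenolysis of the benzylic C2–O1 bond, and A6 itself takes several steps.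
- Comparison: the chosen route gives up this convergence for a stereodefining step of an established type, in which 3,4-cis follows from alkene geometry.

**Alternative 3:** Michael–hemiacetal annulation.
- Disconnection: C4–C4a and O1–C2.
- Forward key step: 3,5-dimethoxyphenol A9 adds through its ortho carbon to the iminium ion formed from (E)-2-isopropyl-5-methylhex-2-enal A10, the aldol dimer of 1, and a chiral primary amine salt. The phenol oxygen then closes the lactol (3R,4S)-4-isobutyl-3-isopropyl-5,7-dimethoxychroman-2-ol A8.
- For: it is the shortest route. Both alkyl groups come from the commodity enal A10 and ring A from the commodity phenol A9, so in step economy it is clearly superior.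
- Against: the α-branched enal A10 gives a hindered iminium ion. C3 is set only by enamine protonation and lies α to the lactol carbon of A8, so it can drift to the 3,4-trans arrangement, the opposite of what 22 needs. A9 can also react para to its hydroxyl group, where no lactol can form. The aryl group must still be attached at C2 of A8 through an O-aryl oxocarbenium ion.
- Comparison: in the chosen route C3 and C4 are fixed kinetically in a cycloaddition and C3 is never adjacent to a carbonyl group afterwards. The price is a longer sequence and a late, more demanding ring A construction.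

Key step: step 7

Remark: 2, 4 and 15 are taken to be catalogue reagents; the ynol ether partner of the key step is the ethyl ether 15, so that the C7 oxygen of the key-step product 20 is protected as an ethyl ether.

## Route

Step 1
Reactants: 1 isovaleraldehyde; 2 ethyl 2-oxo-3-(triphenylphosphoranylidene)propanoate
Product: 3 ethyl (E)-6-methyl-2-oxohept-3-enoate
Conditions: toluene, 80 °C
Reagents that add atoms: none
Why: Wittig olefination with a keto-stabilised ylide, which should give the (E)-enone and does not enolise the aldehyde, so the self-condensations of a direct crossed aldol are avoided.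

Step 2
Reactants: 4 (Z)-1-bromo-2-ethoxyethene; 5 isopropylmagnesium chloride
Product: 6 (Z)-1-ethoxy-3-methylbut-1-ene
Conditions: cat. PdCl2(dppf), Et2O, 0 °C → rt; distillation
Reagents that add atoms: none
Why: Kumada–Corriu cross-coupling; oxidative addition of the alkenyl bromide and reductive elimination proceed with retention, so the (Z)-geometry of 4 is carried into 6, and the dppf ligand is the established choice for coupling secondary alkyl Grignard reagents without isomerisation.

Step 3
Reactants: 3 ethyl (E)-6-methyl-2-oxohept-3-enoate; 6 (Z)-1-ethoxy-3-methylbut-1-ene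
Product: 7 ethyl (2S,3R,4R)-2-ethoxy-4-isobutyl-3-isopropyl-3,4-dihydro-2H-pyran-6-carboxylate
Conditions: cat. Cu(OTf)2, (R,R)-t-Bu-box [2,2′-(propane-2,2-diyl)bis((4R)-4-tert-butyl-4,5-dihydrooxazole)], molecular sieves, THF, 0 °C → rt; enol ether in excess
Reagents that add atoms: none
Why: Inverse-electron-demand hetero-Diels–Alder reaction of a chelating β,γ-unsaturated α-keto ester with an enol ether under Cu(OTf)2–bisoxazoline catalysis, a pure [4+2] addition in which every atom of 3 and 6 ends up in 7; the volatile enol ether is taken in excess and the surplus is recovered unchanged. The endo transition state together with the (Z)-geometry of 6 should place ethoxy, isopropyl and isobutyl on one face (2,3-cis, 3,4-cis). With the (R,R)-ligand the tert-butyl group beside the bound ketone oxygen is expected, from the square-planar chelate model, to cover the Si face of the enone β-carbon, so that 6 adds to its Re face and C3 and C4 are set as needed.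

Step 4
Reactants: 7 ethyl (2S,3R,4R)-2-ethoxy-4-isobutyl-3-isopropyl-3,4-dihydro-2H-pyran-6-carboxylate; 8 1,3,5-trimethoxybenzene
Product: 10 ethyl (2R,3R,4S)-4-isobutyl-3-isopropyl-2-(2,4,6-trimethoxyphenyl)-3,4-dihydro-2H-pyran-6-carboxylate, via cyclic oxocarbenium ion 9 (not isolated)
Conditions: cat. TMSOTf, CH2Cl2, −78 → −40 °C; Et3N quench
Reagents that add atoms: none
Why: Lewis-acid-mediated Friedel–Crafts C-arylation of a cyclic acetal, the reaction type of aryl C-glycoside synthesis: loss of the exocyclic ethoxy group gives 9, which 8 attacks at C2. Isopropyl and isobutyl shield the same face of 9, so the arene should enter from the opposite face and set C2 trans to both; low temperature and a near-stoichiometric amount of 8 limit re-ionisation of the new benzylic C2–O1 bond.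

Step 5
Reactants: 10 ethyl (2R,3R,4S)-4-isobutyl-3-isopropyl-2-(2,4,6-trimethoxyphenyl)-3,4-dihydro-2H-pyran-6-carboxylate
Product: 12 1-[(2R,3R,4S)-4-isobutyl-3-isopropyl-2-(2,4,6-trimethoxyphenyl)-3,4-dihydro-2H-pyran-6-yl]ethanone, via Weinreb amide 11 (not isolated)
Conditions: MeNH(OMe)·HCl, iPrMgCl, THF, −20 °C; then MeMgBr, −20 → 0 °C; aq. NH4Cl
Reagents that add atoms: methylmagnesium bromide, C[Mg]Br; N,O-dimethylhydroxylamine hydrochloride, CNOC.Cl (its atoms remain only in intermediate 11)
Why: Aminolysis of the ester by the magnesium amide of N,O-dimethylhydroxylamine, followed in the same flask by Grignard addition to the Weinreb amide, whose chelated tetrahedral adduct stops at the ketone. The basic conditions spare the enol ether and the acid-labile C2–O1 bond.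

Step 6
Reactants: 12 1-[(2R,3R,4S)-4-isobutyl-3-isopropyl-2-(2,4,6-trimethoxyphenyl)-3,4-dihydro-2H-pyran-6-yl]ethanone
Product: 14 2-diazo-1-[(2R,3R,4S)-4-isobutyl-3-isopropyl-2-(2,4,6-trimethoxyphenyl)-3,4-dihydro-2H-pyran-6-yl]ethanone, via trifluoroacetyl ketone 13 (not isolated)
Conditions: LiN(SiMe3)2, THF, −78 °C; CF3CO2CH2CF3; aq. NH4Cl; then MsN3, Et3N, H2O, MeCN, rt
Reagents that add atoms: methanesulfonyl azide, CS(=O)(=O)N=[N+]=[N-]; 2,2,2-trifluoroethyl trifluoroacetate, O=C(OCC(F)(F)F)C(F)(F)F (its atoms remain only in intermediate 13)
Why: Detrifluoroacetylative diazo transfer: kinetic deprotonation at the methyl group, trifluoroacetylation to 13, then diazo transfer from the sulfonyl azide with loss of the trifluoroacetyl group. This is the standard access to α,β-unsaturated α′-diazo ketones and avoids acid chlorides and free acid.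

Step 7
Reactants: 14 2-diazo-1-[(2R,3R,4S)-4-isobutyl-3-isopropyl-2-(2,4,6-trimethoxyphenyl)-3,4-dihydro-2H-pyran-6-yl]ethanone; 15 ethoxyethyne
Product: 20 (2R,3R,4S)-7-ethoxy-4-isobutyl-3-isopropyl-2-(2,4,6-trimethoxyphenyl)chroman-5-ol, via vinylketene 16 (not isolated), via vinylcyclobutenone 17 (not isolated), via dienylketene 18 (not isolated), via cyclohexadienone 19 (not isolated)
Conditions: hν (300 nm, Pyrex), ClCH2CH2Cl, degassed, rt; then 80 °C, sealed tube; ynol ether in excess
Reagents that add atoms: none
Why: Irradiation expels the diazo nitrogen and the pyranyl carbon C8a migrates from the carbonyl carbon to the diazo carbon (Wolff rearrangement), giving vinylketene 16 in which the former diazo carbon is C8 and the ketene carbon is C5. Ynol ether 15 then adds across the ketene C=C in a [2+2] cycloaddition, its nucleophilic CH carbon bonding to the electrophilic ketene carbon (C5–C6) and its oxygen-bearing carbon to C8 (C7–C8), to give cyclobutenone 17. Ring opening of 17 (4π, by heat or light) cleaves C5–C8 and gives dienylketene 18. Ring A is closed as a six-membered carbocycle by a thermal, disrotatory 6π electrocyclisation of 18, in which the ketene carbon bonds to the enol ether carbon C4a (C4a–C5), and cyclohexadienone 19 tautomerises to the phenol. The closest known reaction type is the photochemical Danheiser benzannulation of α,β-unsaturated and heteroaryl α′-diazo ketones with alkoxy- and siloxyalkynes. No stereocentre is created, since the sp3 centres of 17 and 19 are lost again, and C2, C3 and C4 are spectators under these neutral conditions. The selectivity required is the regiochemistry of the [2+2] step; it is secured by the polarisation of the ynol ether and of the ketene and leads to the 5-hydroxy-7-ethoxy pattern with O1 from the pyran.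

Step 8
Reactants: 20 (2R,3R,4S)-7-ethoxy-4-isobutyl-3-isopropyl-2-(2,4,6-trimethoxyphenyl)chroman-5-ol
Product: 21 (2R,3R,4S)-2-(3,5-diformyl-2,4,6-trimethoxyphenyl)-7-ethoxy-5-hydroxy-4-isobutyl-3-isopropylchroman-6,8-dicarbaldehyde
Conditions: Cl2CHOMe (large excess), TiCl4 (large excess), CH2Cl2, −78 °C → rt; aq. HCl
Reagents that add atoms: dichloromethyl methyl ether, COC(Cl)Cl; water, O (formyl oxygen on hydrolysis)
Why: Rieche formylation, an electrophilic aromatic substitution by the chloro(methoxy)methyl cation; C6, C8, C3′ and C5′ each lie between two oxygen substituents, and on each ring the second formyl group enters meta to the first, so exhaustive formylation should be feasible with excess reagent. Partial loss of alkyl groups ortho to the new aldehydes under TiCl4 would be harmless, because step 9 removes them all.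

Step 9
Reactants: 21 (2R,3R,4S)-2-(3,5-diformyl-2,4,6-trimethoxyphenyl)-7-ethoxy-5-hydroxy-4-isobutyl-3-isopropylchroman-6,8-dicarbaldehyde
Product: 22 sideroxylonal A
Conditions: BBr3 (excess), CH2Cl2, −78 → 0 °C; H2O
Reagents that add atoms: none
Why: Lewis-acid cleavage of aryl alkyl ethers; every alkoxy group is ortho to a formyl group, so boron chelation should assist bromide attack at the alkyl carbon, and aqueous work-up returns the phenols and aldehydes. With two formyl groups on each ring the benzylic C2–O1 bond is deactivated towards ionisation.

## Compound list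

1 | isovaleraldehyde (3-methylbutanal) | CC(C)CC=O | starting material
2 | ethyl 2-oxo-3-(triphenylphosphoranylidene)propanoate | CCOC(=O)C(=O)C=P(c1ccccc1)(c1ccccc1)c1ccccc1 | starting material
3 | ethyl (E)-6-methyl-2-oxohept-3-enoate | CCOC(=O)C(=O)/C=C/CC(C)C | intermediate
4 | (Z)-1-bromo-2-ethoxyethene | Br/C=C\OCC | starting material
5 | isopropylmagnesium chloride | CC(C)[Mg]Cl | starting material
6 | (Z)-1-ethoxy-3-methylbut-1-ene | CCO/C=C\C(C)C | intermediate
7 | ethyl (2S,3R,4R)-2-ethoxy-4-isobutyl-3-isopropyl-3,4-dihydro-2H-pyran-6-carboxylate (ethoxy, isopropyl and isobutyl all cis) | CC(C)C[C@@H]1C=C(C(=O)OCC)O[C@H](OCC)[C@@H]1C(C)C | intermediate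
8 | 1,3,5-trimethoxybenzene | COc1cc(OC)cc(OC)c1 | starting material
9 | (3R,4R)-6-(ethoxycarbonyl)-4-isobutyl-3-isopropyl-3,4-dihydropyrylium (cyclic oxocarbenium ion, O1=C2) | CC(C)C[C@@H]1C=C(C(=O)OCC)[O+]=C[C@@H]1C(C)C | intermediate
10 | ethyl (2R,3R,4S)-4-isobutyl-3-isopropyl-2-(2,4,6-trimethoxyphenyl)-3,4-dihydro-2H-pyran-6-carboxylate | CC(C)C[C@@H]1C=C(C(=O)OCC)O[C@@H](c2c(OC)cc(OC)cc2OC)[C@@H]1C(C)C | intermediate
11 | (2R,3R,4S)-4-isobutyl-3-isopropyl-N-methoxy-N-methyl-2-(2,4,6-trimethoxyphenyl)-3,4-dihydro-2H-pyran-6-carboxamide | CC(C)C[C@@H]1C=C(C(=O)N(C)OC)O[C@@H](c2c(OC)cc(OC)cc2OC)[C@@H]1C(C)C | intermediate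
12 | 1-[(2R,3R,4S)-4-isobutyl-3-isopropyl-2-(2,4,6-trimethoxyphenyl)-3,4-dihydro-2H-pyran-6-yl]ethanone | CC(C)C[C@@H]1C=C(C(C)=O)O[C@@H](c2c(OC)cc(OC)cc2OC)[C@@H]1C(C)C | intermediate
13 | 4,4,4-trifluoro-1-[(2R,3R,4S)-4-isobutyl-3-isopropyl-2-(2,4,6-trimethoxyphenyl)-3,4-dihydro-2H-pyran-6-yl]butane-1,3-dione | CC(C)C[C@@H]1C=C(C(=O)CC(=O)C(F)(F)F)O[C@@H](c2c(OC)cc(OC)cc2OC)[C@@H]1C(C)C | intermediate
14 | 2-diazo-1-[(2R,3R,4S)-4-isobutyl-3-isopropyl-2-(2,4,6-trimethoxyphenyl)-3,4-dihydro-2H-pyran-6-yl]ethanone | CC(C)C[C@@H]1C=C(C(=O)C=[N+]=[N-])O[C@@H](c2c(OC)cc(OC)cc2OC)[C@@H]1C(C)C | intermediate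
15 | ethoxyethyne | C#COCC | starting material
16 | 2-[(2R,3R,4S)-4-isobutyl-3-isopropyl-2-(2,4,6-trimethoxyphenyl)-3,4-dihydro-2H-pyran-6-yl]ethenone (vinylketene) | CC(C)C[C@@H]1C=C(C=C=O)O[C@@H](c2c(OC)cc(OC)cc2OC)[C@@H]1C(C)C | intermediate
17 | 3-ethoxy-4-[(2R,3R,4S)-4-isobutyl-3-isopropyl-2-(2,4,6-trimethoxyphenyl)-3,4-dihydro-2H-pyran-6-yl]cyclobut-2-en-1-one (both configurations at the cyclobutenone carbon C4) | CC(C)C[C@@H]1C=C(C2C(=O)C=C2OCC)O[C@@H](c2c(OC)cc(OC)cc2OC)[C@@H]1C(C)C | intermediate
18 | (3E)-3-ethoxy-4-[(2R,3R,4S)-4-isobutyl-3-isopropyl-2-(2,4,6-trimethoxyphenyl)-3,4-dihydro-2H-pyran-6-yl]buta-1,3-dien-1-one (ketene arm cis to the pyranyl group) | CC(C)C[C@@H]1C=C(/C=C(/OCC)C=C=O)O[C@@H](c2c(OC)cc(OC)cc2OC)[C@@H]1C(C)C | intermediate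
19 | (2R,3R,4S)-7-ethoxy-4-isobutyl-3-isopropyl-2-(2,4,6-trimethoxyphenyl)-2,3,4,4a-tetrahydro-5H-chromen-5-one (C4a unspecified) | CC(C)C[C@@H]1C2C(=O)C=C(OCC)C=C2O[C@@H](c2c(OC)cc(OC)cc2OC)[C@@H]1C(C)C | intermediate
20 | (2R,3R,4S)-7-ethoxy-4-isobutyl-3-isopropyl-2-(2,4,6-trimethoxyphenyl)chroman-5-ol | CC(C)C[C@@H]1c2c(O)cc(OCC)cc2O[C@@H](c2c(OC)cc(OC)cc2OC)[C@@H]1C(C)C | intermediate
21 | (2R,3R,4S)-2-(3,5-diformyl-2,4,6-trimethoxyphenyl)-7-ethoxy-5-hydroxy-4-isobutyl-3-isopropylchroman-6,8-dicarbaldehyde | CC(C)C[C@@H]1c2c(O)c(C=O)c(OCC)c(C=O)c2O[C@@H](c2c(OC)c(C=O)c(OC)c(C=O)c2OC)[C@@H]1C(C)C | intermediate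
22 | sideroxylonal A, (2R,3R,4S)-2-(3,5-diformyl-2,4,6-trihydroxyphenyl)-5,7-dihydroxy-4-isobutyl-3-isopropylchroman-6,8-dicarbaldehyde | CC(C)C[C@@H]1c2c(O)c(C=O)c(O)c(C=O)c2O[C@@H](c2c(O)c(C=O)c(O)c(C=O)c2O)[C@@H]1C(C)C | target

## Step count and least certain steps

Total: 9 steps. Longest linear sequence: 8 steps (steps 1, 3, 4, 5, 6, 7, 8 and 9); step 2 is a one-step side branch.

**Step 7, the key step.**
- What may go wrong: secondary photochemistry of the electron-rich aryl and enol ether chromophores during irradiation; capture of the ketene by the product phenol as it forms (O-acylation); and stalling at the cyclobutenone stage if the thermal stage has to be kept mild because the ynol ether is volatile and heat-sensitive.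
- Fallback, setting out from 14 and coming back at 20: ketene formation is separated from the photochemistry. Compound 14 is rearranged alone with water as the trap (PhCO2Ag, Et3N, aqueous THF) to the homologous acid 2-[(2R,3R,4S)-4-isobutyl-3-isopropyl-2-(2,4,6-trimethoxyphenyl)-3,4-dihydro-2H-pyran-6-yl]acetic acid F1. This is converted under neutral conditions with 1-chloro-N,N,2-trimethylprop-1-en-1-amine into the acid chloride 2-[(2R,3R,4S)-4-isobutyl-3-isopropyl-2-(2,4,6-trimethoxyphenyl)-3,4-dihydro-2H-pyran-6-yl]acetyl chloride F2. Dehydrochlorination of F2 with Et3N in toluene at 80 °C in the presence of 15 regenerates 16 without light, and the same cycloaddition, ring opening and electrocyclisation should lead to 20.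

**Step 3.**
- What may go wrong: slow cycloaddition, because the C3–C4 bond joins two carbons that each carry a branched group, with erosion of endo selectivity or of enantioselectivity; Lewis-acid isomerisation of the enol ether to its (E)-isomer; and a facial sense opposite to the chelate model, which would lead into the mirror-image series and would be answered by the other ligand enantiomer.
- Fallback, setting out from 3 and 6 and coming back at 7: the cycloaddition is run racemically under the achiral lanthanide Lewis acid Eu(fod)3 (neat, 50 °C, or under high pressure), conditions that accept hindered enol ethers and remain endo-selective. This should give 7 together with its enantiomer ethyl (2R,3S,4S)-2-ethoxy-4-isobutyl-3-isopropyl-3,4-dihydro-2H-pyran-6-carboxylate F3. The two are separated by preparative chromatography on a chiral stationary phase, and 7 re-enters the route.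

**Step 4.**
- What may go wrong: re-ionisation of the new, doubly activated benzylic C2–O1 bond under the Lewis acid, which leads to a second arylation with ring opening or to loss of facial control at C2.
- A minor share of the C2 epimer would be tolerable, because after step 7 the chroman is biased towards 2,3-trans and the Lewis-acidic steps 8 and 9 allow C2 to equilibrate.
- Fallback, setting out from 7 and coming back at 10: the acid-driven arylation is replaced by an organometallic one. TMSBr converts 7 into the anomeric bromide ethyl (3R,4R)-2-bromo-4-isobutyl-3-isopropyl-3,4-dihydro-2H-pyran-6-carboxylate F4. This is treated without purification, in toluene, with bis(2,4,6-trimethoxyphenyl)zinc F5, prepared from 8 by lithiation with n-BuLi and transmetalation with ZnBr2. Aryl transfer to the anomeric carbon, anti to the two alkyl groups, should give 10 in a medium free of strong acid.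

**Step 8.**
- What may go wrong: incomplete formylation, each ring stopping after its first aldehyde; and ionisation at C2 (cleavage of C2–O1 or loss of ring B by retro-Friedel–Crafts reaction) before the first formyl group has deactivated ring B.
- Fallback, setting out from 20 and coming back at 22: the order is reversed. BBr3 is applied first and should give the hexaphenol (2R,3R,4S)-4-isobutyl-3-isopropyl-2-(2,4,6-trihydroxyphenyl)chroman-5,7-diol F6. Fourfold Vilsmeier–Haack formylation (POCl3, DMF; aqueous hydrolysis) of the two free phloroglucinol rings, a reaction suited to diformylation of phloroglucinols and needing no strong Lewis acid, would then give 22 directly.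

**Step 9.**
- What may go wrong: cleavage of the benzylic C2–O1 ether by the boron halide in competition with the four alkyl ethers, or incomplete removal of the C7 ethyl group.
- Fallback, setting out from 21 and coming back at 22, with no new compound: nucleophilic dealkylation with a thiolate (NaSEt, DMF, 100–120 °C; acidic work-up). The thiolate attacks the unhindered alkyl carbons by substitution and should leave the secondary, hindered benzylic ether carbon alone; the ethyl group falls more slowly than the methyl groups, hence the higher temperature.

## Further compounds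

F1 | step 7 | 2-[(2R,3R,4S)-4-isobutyl-3-isopropyl-2-(2,4,6-trimethoxyphenyl)-3,4-dihydro-2H-pyran-6-yl]acetic acid | CC(C)C[C@@H]1C=C(CC(=O)O)O[C@@H](c2c(OC)cc(OC)cc2OC)[C@@H]1C(C)C
F2 | step 7 | 2-[(2R,3R,4S)-4-isobutyl-3-isopropyl-2-(2,4,6-trimethoxyphenyl)-3,4-dihydro-2H-pyran-6-yl]acetyl chloride | CC(C)C[C@@H]1C=C(CC(=O)Cl)O[C@@H](c2c(OC)cc(OC)cc2OC)[C@@H]1C(C)C
F3 | step 3 | ethyl (2R,3S,4S)-2-ethoxy-4-isobutyl-3-isopropyl-3,4-dihydro-2H-pyran-6-carboxylate (enantiomer of 7) | CC(C)C[C@H]1C=C(C(=O)OCC)O[C@@H](OCC)[C@H]1C(C)C
F4 | step 4 | ethyl (3R,4R)-2-bromo-4-isobutyl-3-isopropyl-3,4-dihydro-2H-pyran-6-carboxylate (anomeric mixture) | CC(C)C[C@@H]1C=C(C(=O)OCC)OC(Br)[C@@H]1C(C)C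
F5 | step 4 | bis(2,4,6-trimethoxyphenyl)zinc | COc1cc(OC)c([Zn]c2c(OC)cc(OC)cc2OC)c(OC)c1
F6 | step 8 | (2R,3R,4S)-4-isobutyl-3-isopropyl-2-(2,4,6-trihydroxyphenyl)chroman-5,7-diol | CC(C)C[C@@H]1c2c(O)cc(O)cc2O[C@@H](c2c(O)cc(O)cc2O)[C@@H]1C(C)C
F0 | step 9 | none | none
A1 | alternative 1 | 2-[(3R,4S)-2,6-dimethyl-4-(2,4,6-trimethoxyphenyl)heptan-3-yl]-4,4,5,5-tetramethyl-1,3,2-dioxaborolane | CC(C)C[C@H](c1c(OC)cc(OC)cc1OC)[C@@H](C(C)C)B1OC(C)(C)C(C)(C)O1
A2 | alternative 1 | 4,4,5,5-tetramethyl-2-[(Z)-4-methylpent-1-enyl]-1,3,2-dioxaborolane | CC(C)C/C=C\B1OC(C)(C)C(C)(C)O1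
A3 | alternative 1 | isopropyllithium | [Li]C(C)C
A4 | alternative 1 | 2,4,6-trimethoxyphenyl trifluoromethanesulfonate | COc1cc(OC)c(OS(=O)(=O)C(F)(F)F)c(OC)c1
A5 | alternative 2 | (2R,3S,4S)-5,7-dimethoxy-4-(2-methylprop-1-enyl)-3-(prop-1-en-2-yl)-2-(2,4,6-trimethoxyphenyl)chroman | CC(C)=C[C@@H]1c2c(OC)cc(OC)cc2O[C@@H](c2c(OC)cc(OC)cc2OC)[C@@H]1C(C)=C
A6 | alternative 2 | 2-(2,6-dimethylhepta-2,5-dien-4-yl)-3,5-dimethoxyphenol | COc1cc(O)c(C(C=C(C)C)C=C(C)C)c(OC)c1
A7 | alternative 2 | 2,4,6-trimethoxybenzaldehyde | COc1cc(OC)c(C=O)c(OC)c1
A8 | alternative 3 | (3R,4S)-4-isobutyl-3-isopropyl-5,7-dimethoxychroman-2-ol (anomeric mixture) | CC(C)C[C@@H]1c2c(OC)cc(OC)cc2OC(O)[C@@H]1C(C)C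
A9 | alternative 3 | 3,5-dimethoxyphenol | COc1cc(O)cc(OC)c1
A10 | alternative 3 | (E)-2-isopropyl-5-methylhex-2-enal | CC(C)C/C=C(/C=O)C(C)C
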